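**Retrosynthetic overview**

1. Last bond: C-4–CH3, by adding MeMgBr to a 15-nor 4-ketone from the α face. This gives 4β-OH/4α-CH3; water capture at a C-4 cation is anti and would give the 4α-ol, so C-15 is left out of the cyclisation substrate and added last.
2. The ketone comes from a 15-nor-eudesman-4-ol made in one step that forms ArCH2–C-1, C-5–C-10 and C-4–O: an o-quinone methide attacks an (E,E)-ten-membered 1,5-diene, the ring closes across itself, and water ends the cascade.
3. The o-quinone methide comes from DDQ dehydrogenation of a fully substituted C-methyl formyl acyl phloroglucinol, two steps from a C-methylphloroglucinol.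
4. The ten-membered diene comes from alkenyl triflate reduction ⇐ anionic oxy-Cope ring expansion of a trans-1,2-divinylcyclohexanol ⇐ α-vinylation and vinyl addition on a chiral-pool cyclohexenone that supplies C-7.
5. Ring order: cyclohexane (chiral pool) → ten-membered ring → rings A and B of the decalin together in the transannular step. The arene ring is bought.

Assumption: eudesmane numbering is used for the terpenoid part (C-1 bears the benzylic CH2, C-4 the carbinol, C-7 the isopropenyl group, C-10 the angular methyl); the target is then (1S,4S,5R,7R,10S), i.e. 1β-CH2Ar, 4β-OH, 4α-CH3, 5α-H, 7β-isopropenyl, 10β-CH3.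

**Route**

Step 1
Reactants: 1 2,4,6-trihydroxytoluene; 2 3-methylbutanoyl chloride
Product: 3 3-methyl-1-(2,4,6-trihydroxy-3-methylphenyl)butan-1-one
Conditions: AlCl3, PhNO2/CH2Cl2, 0 → 60 °C; aq. HCl
Reagents that add atoms: none
Why: Friedel–Crafts C-acylation of the electron-rich phloroglucinol ring, in which the two free ring positions are equivalent and the first acyl group deactivates the ring against a second acylation.

Step 2
Reactants: 3 3-methyl-1-(2,4,6-trihydroxy-3-methylphenyl)butan-1-one
Product: 4 grandinol (2,4,6-trihydroxy-3-methyl-5-(3-methylbutanoyl)benzaldehyde)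
Conditions: POCl3, DMF, EtOAc, 0 → 25 °C; then H2O, 50 °C
Reagents that add atoms: N,N-dimethylformamide (CN(C)C=O); water (O)
Why: Vilsmeier–Haack formylation at the only free ring position, which is still activated by two ortho hydroxyl groups and one para hydroxyl group.

Step 3
Reactants: 5 (R)-(−)-carvone
Product: 7 (2R,5R)-2-ethenyl-2-methyl-5-(prop-1-en-2-yl)cyclohexan-1-one, via lithium enolate 6 (not isolated)
Conditions: LiBH(s-Bu)3, THF, −78 °C; then vinyl bromide, Pd2(dba)3, t-Bu3P, THF, −78 → 25 °C
Reagents that add atoms: vinyl bromide (C=CBr)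
Why: Proposed new method: 1,4-hydride delivery from LiBH(s-Bu)3 gives the regiodefined tetrasubstituted enolate 6 without touching the isopropenyl group (known reductive enolate formation from carvone), and oxidative addition of vinyl bromide to zerovalent palladium, transmetalation of 6 and reductive elimination then forge the quaternary C-2 (closest known reaction: Pd-catalysed α-vinylation of preformed ketone enolates to α-quaternary ketones), with C–C bond formation axial on the half-chair enolate and therefore cis to the equatorial isopropenyl group, as in alkylations of this enolate, giving the (2R,5R) isomer.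

Step 4
Reactants: 7 (2R,5R)-2-ethenyl-2-methyl-5-(prop-1-en-2-yl)cyclohexan-1-one
Product: 8 (1S,2R,5R)-1,2-diethenyl-2-methyl-5-(prop-1-en-2-yl)cyclohexan-1-ol
Conditions: CH2=CHMgBr, CeCl3, THF, −78 → 0 °C
Reagents that add atoms: vinylmagnesium bromide (C=C[Mg]Br)
Why: 1,2-Addition of the vinyl nucleophile (CeCl3 suppresses enolisation) to the chair conformer with equatorial isopropenyl and axial C-2 vinyl occurs anti to that axial vinyl group (axial attack), which sets C-1 as S and gives the trans-1,2-divinyl carbinol needed for an (E,E)-selective ring expansion.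

Step 5
Reactants: 8 (1S,2R,5R)-1,2-diethenyl-2-methyl-5-(prop-1-en-2-yl)cyclohexan-1-ol
Product: 11 (1Z,5E,9R)-6-methyl-9-(prop-1-en-2-yl)cyclodeca-1,5-dien-1-yl trifluoromethanesulfonate, via potassium alkoxide 9 (not isolated), via potassium enolate 10 (not isolated)
Conditions: KH, 18-crown-6, THF, 0 → 50 °C; then PhNTf2, −78 → 0 °C
Reagents that add atoms: N-phenylbis(trifluoromethanesulfonimide) (O=S(=O)(N(c1ccccc1)S(=O)(=O)C(F)(F)F)C(F)(F)F)
Why: Anionic oxy-Cope rearrangement of alkoxide 9 through the chair transition state in which both ring bonds are equatorial (trans-divinyl arrangement) expands the cyclohexane to the ten-membered enolate 10 with E geometry at the new trisubstituted alkene and a ring-trans enolate, which PhNTf2 traps on oxygen; the carvone-derived stereocentre is untouched and the two carbinol-stage stereocentres are erased on purpose.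

Step 6
Reactants: 11 (1Z,5E,9R)-6-methyl-9-(prop-1-en-2-yl)cyclodeca-1,5-dien-1-yl trifluoromethanesulfonate
Product: 12 (1E,5E,8R)-1-methyl-8-(prop-1-en-2-yl)cyclodeca-1,5-diene (15-nor-germacrene A)
Conditions: Pd(OAc)2, PPh3, n-Bu3N (3 equiv), HCO2H (2 equiv), DMF, 40 °C
Reagents that add atoms: none
Why: Palladium-catalysed formate reduction of the alkenyl triflate (oxidative addition, formate-to-hydride exchange with loss of CO2, reductive elimination) replaces OTf by H with retention of alkene geometry and gives the acid- and heat-sensitive (E,E)-1,5-diene under amine-buffered conditions at 40 °C, well below the temperature of Cope rearrangement.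

Step 7
Reactants: 4 grandinol; 12 (1E,5E,8R)-1-methyl-8-(prop-1-en-2-yl)cyclodeca-1,5-diene (1.5 equiv)
Product: 14 3-{[(1S,4R,5R,7R,10S)-4-hydroxy-15-nor-eudesm-11-en-1-yl]methyl}-2,4,6-trihydroxy-5-(3-methylbutanoyl)benzaldehyde, via o-quinone methide 13 (not isolated)
Conditions: DDQ (1.0 equiv, slow addition), MeNO2/H2O 9:1, 0 → 20 °C
Reagents that add atoms: water (O)
Why: Proposed new method: DDQ dehydrogenates the ortho-methyl phenol 4 to the o-quinone methide 13 (known for grandinol), whose methylene carbon attacks C-1 of the strained trisubstituted (E)-alkene of 12 from its outer face while the C-4=C-5 π bond, held across the ring in the crossed chair–chair conformer with the isopropenyl group equatorial, closes C-5–C-10 anti to the incoming electrophile and water captures C-4 (the aqueous medium keeps the phenol protonated and any chroman from O-closure can re-ionise at its tertiary C–O bond), so that C-1 (β-CH2Ar), C-10 (β-CH3) and C-5 (α-H, trans-decalin) are set in one operation relative to C-7; the closest known reaction types are o-quinone methide additions to strained terpene alkenes and the electrophile-induced anti transannular cyclisation of (E,E)-cyclodeca-1,5-dienes and germacrenes to trans-decalins.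

Step 8
Reactants: 14 3-{[(1S,4R,5R,7R,10S)-4-hydroxy-15-nor-eudesm-11-en-1-yl]methyl}-2,4,6-trihydroxy-5-(3-methylbutanoyl)benzaldehyde
Product: 15 3-{[(1S,5R,7R,10S)-4-oxo-15-nor-eudesm-11-en-1-yl]methyl}-2,4,6-trihydroxy-5-(3-methylbutanoyl)benzaldehyde
Conditions: Dess–Martin periodinane, CH2Cl2, 0 → 20 °C
Reagents that add atoms: none
Why: Dess–Martin oxidation of the secondary alcohol under near-neutral conditions converges both possible C-4 epimers on one ketone and leaves the aldehyde, the hydrogen-bonded phenols and the alkene untouched, while the ring-fusion centre C-5, now α to the ketone, is already in the more stable trans arrangement.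

Step 9
Reactants: 15 3-{[(1S,5R,7R,10S)-4-oxo-15-nor-eudesm-11-en-1-yl]methyl}-2,4,6-trihydroxy-5-(3-methylbutanoyl)benzaldehyde
Product: 18 3-{[(1S,4S,5R,7R,10S)-4-hydroxyeudesm-11-en-1-yl]methyl}-2,4,6-trihydroxy-5-(3-methylbutanoyl)benzaldehyde (the target), via N-butyl aldimine 16 (not isolated), via carbinol aldimine 17 (not isolated)
Conditions: n-BuNH2 (1.05 equiv), 4 Å molecular sieves, THF, 20 °C; then CeCl3, MeMgBr (6 equiv), −78 → −30 °C; then 1 M aq. HCl, THF, 0 °C
Reagents that add atoms: methylmagnesium bromide (C[Mg]Br)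
Why: Condensation of n-BuNH2 with the activated aryl aldehyde masks it in the flask as the hydrogen-bonded aldimine 16, whose magnesium salt and the phenolate-flanked aryl ketone do not accept MeMgBr at low temperature, so MeMgBr/CeCl3 adds only to the C-4 ketone (1,2-addition) and does so from the α face because the β-axial approach is blocked by the syn-axial C-10 methyl group, which sets the 4β-hydroxy-4α-methyl carbinol as in methyl additions to decalones with an angular methyl group, and aqueous acid then hydrolyses 17 to the aldehyde.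

**Compound list**

1 | 2,4,6-trihydroxytoluene (2-methylbenzene-1,3,5-triol) | Cc1c(O)cc(O)cc1O | starting material
2 | 3-methylbutanoyl chloride (isovaleryl chloride) | CC(C)CC(Cl)=O | starting material
3 | 3-methyl-1-(2,4,6-trihydroxy-3-methylphenyl)butan-1-one | CC(C)CC(=O)c1c(O)cc(O)c(C)c1O | intermediate
4 | grandinol, 2,4,6-trihydroxy-3-methyl-5-(3-methylbutanoyl)benzaldehyde | CC(C)CC(=O)c1c(O)c(C)c(O)c(C=O)c1O | intermediate
5 | (R)-(−)-carvone, (5R)-2-methyl-5-(prop-1-en-2-yl)cyclohex-2-en-1-one | O=C1C(C)=CC[C@@H](C(C)=C)C1 | starting material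
6 | lithium (5R)-2-methyl-5-(prop-1-en-2-yl)cyclohex-1-en-1-olate | [Li+].[O-]C1=C(C)CC[C@@H](C(C)=C)C1 | intermediate
7 | (2R,5R)-2-ethenyl-2-methyl-5-(prop-1-en-2-yl)cyclohexan-1-one (vinyl cis to isopropenyl) | C=C[C@@]1(C)CC[C@@H](C(C)=C)CC1=O | intermediate
8 | (1S,2R,5R)-1,2-diethenyl-2-methyl-5-(prop-1-en-2-yl)cyclohexan-1-ol (the two vinyl groups trans) | C=C[C@@]1(C)CC[C@@H](C(C)=C)C[C@]1(O)C=C | intermediate
9 | potassium (1S,2R,5R)-1,2-diethenyl-2-methyl-5-(prop-1-en-2-yl)cyclohexan-1-olate | C=C[C@@]1(C)CC[C@@H](C(C)=C)C[C@]1([O-])C=C.[K+] | intermediate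
10 | potassium (1Z,5E,9R)-6-methyl-9-(prop-1-en-2-yl)cyclodeca-1,5-dien-1-olate | C=C(C)[C@@H]1CC/C(C)=C/CC/C=C([O-])/C1.[K+] | intermediate
11 | (1Z,5E,9R)-6-methyl-9-(prop-1-en-2-yl)cyclodeca-1,5-dien-1-yl trifluoromethanesulfonate | C=C(C)[C@@H]1CC/C(C)=C/CC/C=C(OS(=O)(=O)C(F)(F)F)/C1 | intermediate
12 | (1E,5E,8R)-1-methyl-8-(prop-1-en-2-yl)cyclodeca-1,5-diene (15-nor-germacrene A) | C=C(C)[C@@H]1CC/C(C)=C/CC/C=C/C1 | intermediate
13 | grandinol o-quinone methide, 2,4-dihydroxy-5-methylidene-3-(3-methylbutanoyl)-6-oxocyclohexa-1,3-diene-1-carbaldehyde | O=CC1=C(O)C(C(=O)CC(C)C)=C(O)C(=C)C1=O | intermediate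
14 | 3-{[(1S,4R,5R,7R,10S)-4-hydroxy-15-nor-eudesm-11-en-1-yl]methyl}-2,4,6-trihydroxy-5-(3-methylbutanoyl)benzaldehyde (1β-CH2Ar, 4α-OH, 5α-H, 7β-isopropenyl, 10β-CH3) | C=C(C)[C@@H]1CC[C@@]2(C)[C@H](Cc3c(O)c(C=O)c(O)c(C(=O)CC(C)C)c3O)CC[C@@H](O)[C@@H]2C1 | intermediate
15 | 3-{[(1S,5R,7R,10S)-4-oxo-15-nor-eudesm-11-en-1-yl]methyl}-2,4,6-trihydroxy-5-(3-methylbutanoyl)benzaldehyde | C=C(C)[C@@H]1CC[C@@]2(C)[C@H](Cc3c(O)c(C=O)c(O)c(C(=O)CC(C)C)c3O)CCC(=O)[C@@H]2C1 | intermediate
16 | N-butyl aldimine of 15 (aryl CH=N–n-Bu, E) | C=C(C)[C@@H]1CC[C@@]2(C)[C@H](Cc3c(O)c(/C=N/CCCC)c(O)c(C(=O)CC(C)C)c3O)CCC(=O)[C@@H]2C1 | intermediate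
17 | N-butyl aldimine of 18 (aryl CH=N–n-Bu, E; 4β-OH, 4α-CH3) | C=C(C)[C@@H]1CC[C@@]2(C)[C@H](Cc3c(O)c(/C=N/CCCC)c(O)c(C(=O)CC(C)C)c3O)CC[C@](C)(O)[C@@H]2C1 | intermediate
18 | 3-{[(1S,4S,5R,7R,10S)-4-hydroxyeudesm-11-en-1-yl]methyl}-2,4,6-trihydroxy-5-(3-methylbutanoyl)benzaldehyde (1β-CH2Ar, 4β-OH, 4α-CH3, 5α-H, 7β-isopropenyl, 10β-CH3) | C=C(C)[C@@H]1CC[C@@]2(C)[C@H](Cc3c(O)c(C=O)c(O)c(C(=O)CC(C)C)c3O)CC[C@](C)(O)[C@@H]2C1 | target

**Step count and risks**

Total step count: 9. Longest linear sequence: 7 steps (steps 3 to 9, from 5).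

The three steps most likely to fail:

Step 7 (the cascade). The o-quinone methide may close on oxygen to a chroman or be intercepted by the isopropenyl group. The secondary C-4 cation may suffer a hydride shift from C-5. DDQ and its acidic hydroquinone may consume the acid-sensitive diene. The fallback keeps oxidant and diene apart and sets out from 4 and 12. DDQ in acetic acid converts 4 into the benzylic acetate [3-formyl-2,4,6-trihydroxy-5-(3-methylbutanoyl)phenyl]methyl acetate F2. F2 is then added to 12 in NaOAc-buffered water/MeNO2 at 20 to 40 °C, where loss of acetate regenerates 13 under oxidant-free, near-neutral conditions. The sequence comes back to the route at 14.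

Step 3 (one-pot reductive α-vinylation). The hindered tetrasubstituted enolate may couple slowly, equilibrate to the C-6 enolate, or give O-vinylation. The fallback sets out from 5. The same LiBH(s-Bu)3-derived enolate is added to phenyl vinyl sulfoxide (Michael addition) to give the keto sulfoxide (2R,5R)-2-methyl-2-[2-(phenylsulfinyl)ethyl]-5-(prop-1-en-2-yl)cyclohexan-1-one F1. Thermal syn-elimination of benzenesulfenic acid (toluene, NaHCO3, 110 °C) then comes back to the route at 7.

Step 9 (methyl addition beside an aryl aldehyde). The masked aldehyde may still be attacked, or the imine may resist mild hydrolysis. The fallback runs the last three steps in a series without the formyl group and sets out from 3 and 12. DDQ oxidation of 3 in the presence of 12 and water gives the des-formyl alcohol 1-(3-{[(1S,4R,5R,7R,10S)-4-hydroxy-15-nor-eudesm-11-en-1-yl]methyl}-2,4,6-trihydroxyphenyl)-3-methylbutan-1-one F3. Dess–Martin oxidation gives the des-formyl ketone 1-(3-{[(1S,5R,7R,10S)-4-oxo-15-nor-eudesm-11-en-1-yl]methyl}-2,4,6-trihydroxyphenyl)-3-methylbutan-1-one F4. MeMgBr/CeCl3, now with no aldehyde to mask, gives the des-formyl carbinol 1-(3-{[(1S,4S,5R,7R,10S)-4-hydroxyeudesm-11-en-1-yl]methyl}-2,4,6-trihydroxyphenyl)-3-methylbutan-1-one F5. Vilsmeier formylation (POCl3, DMF, 0 °C) of the one free ring position then comes back to the route at 18.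

**Further compounds**

F1 | step 3 | (2R,5R)-2-methyl-2-[2-(phenylsulfinyl)ethyl]-5-(prop-1-en-2-yl)cyclohexan-1-one | O=S(c1ccccc1)CC[C@@]1(C)CC[C@@H](C(C)=C)CC1=O
F2 | step 7 | [3-formyl-2,4,6-trihydroxy-5-(3-methylbutanoyl)phenyl]methyl acetate | CC(=O)OCc1c(O)c(C=O)c(O)c(C(=O)CC(C)C)c1O
F3 | step 9 | 1-(3-{[(1S,4R,5R,7R,10S)-4-hydroxy-15-nor-eudesm-11-en-1-yl]methyl}-2,4,6-trihydroxyphenyl)-3-methylbutan-1-one | C=C(C)[C@@H]1CC[C@@]2(C)[C@H](Cc3c(O)cc(O)c(C(=O)CC(C)C)c3O)CC[C@@H](O)[C@@H]2C1
F4 | step 9 | 1-(3-{[(1S,5R,7R,10S)-4-oxo-15-nor-eudesm-11-en-1-yl]methyl}-2,4,6-trihydroxyphenyl)-3-methylbutan-1-one | C=C(C)[C@@H]1CC[C@@]2(C)[C@H](Cc3c(O)cc(O)c(C(=O)CC(C)C)c3O)CCC(=O)[C@@H]2C1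
F5 | step 9 | 1-(3-{[(1S,4S,5R,7R,10S)-4-hydroxyeudesm-11-en-1-yl]methyl}-2,4,6-trihydroxyphenyl)-3-methylbutan-1-one | C=C(C)[C@@H]1CC[C@@]2(C)[C@H](Cc3c(O)cc(O)c(C(=O)CC(C)C)c3O)CC[C@](C)(O)[C@@H]2C1
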